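In a one-step world every starting material consumed would stand as mono adduct, so one clock would give the answer.

| setting | winter | midnight | alder | birch | elm |
|---|---|---|---|---|---|
| starting material | 0.10 M | 0.10 M | 0.10 M | 0.10 M | 0.10 M |
| coupling partner | 0.043 M | 0.13 M | 0.0500 M | 0.120 M | 0.150 M |
| remark | run made earlier | run made earlier |  |  |  |
| time |  |  | 1.5 h | 1.5 h | 1.5 h |

- winter (time / min: mono adduct / %, starting material / %): 12.0: 16.6, 78.2; 30.0: 24.8, 66.1; 60.0: 29.0, 60.4; 90.0: 29.4, 59.6
- midnight (time / min: mono adduct / %, starting material / %): 12.0: 38.7, 45.9; 30.0: 54.1, 22.6; 60.0: 61.9, 12.4; 90.0: 63.8, 7.1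

(readings scatter by 0.5 percentage points)

* amount of mono adduct at the end, in percent of the starting material charged, for each flask in turn (alder, birch, elm)

- a reading or a percentage of mono adduct counts all its forms, free or not

The winter run refuses that world, and so does the midnight run, so take the end readings of both. Let b be partner charged per starting material, x the fraction consumed, and reckon the clock (rate constant times starting charge times time) from the law of one second-order step:

clock = ln[(b − x) / (b(1 − x))] / (b − 1)

Winter: b 0.430, x 40.4%, clock 4.01, ratio 0.728

Midnight: b 1.30, x 92.9%, clock 4.64, ratio 0.687

Call that last ratio, mono adduct standing per starting material consumed, the keep; it is a selectivity. It moves by 0.0410 between these two runs, so it can be carried. The asked time equals the last reading. My own reckoning draws clock and keep as straight lines in b, turns the clock back into x, and multiplies x by the keep: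

Alder: b 0.500, clock 4.06, x 0.465, keep 0.724, mono adduct 33.7%

Birch: b 1.20, clock 4.57, x 0.900, keep 0.691, mono adduct 62.2%

Elm: b 1.50, clock 4.78, x 0.967, keep 0.677, mono adduct 65.5%

The weak link is the winter clock: as fractions of the starting material charged, b is 43.0% and x is 40.4%, and the clock is read from the small gap b − x between them, which the scatter shakes. With the midnight clock in its place, alder comes to 34.3%, a shift of 0.67 percentage points.

The forecast says 33.7%, 62.5% and 65.5%, on the ground that “a parallel side path takes about 27%”; its birch stands above mine.

The flasks give 33.5% in alder, 62.6% in birch and 65.4% in elm, and the forecast held.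

    starting material + coupling partner → mono adduct (k = 0.500 M⁻¹ min⁻¹)
    starting material + coupling partner → other mono adduct (k = 0.170 M⁻¹ min⁻¹)
    coupling partner + mono adduct → double product (k = 0.260 M⁻¹ min⁻¹)
    coupling partner + other mono adduct → double product (k = 0.270 M⁻¹ min⁻¹)
    crystals ⇌ mono adduct, rate k5*(cs5 - [mono adduct]) while solid is left; crystals form when [mono adduct] > cs5 (solubility = 5.00 mM, k = 7.90 min⁻¹)

In alder, partner goes into mono adduct at 2.9 times the rate it goes into other mono adduct, at the start as at the asked time; as a keep that is 0.744, and alder ends with a keep of 0.721. In birch, 67.1% went through the first step and 22.8% through the second, a keep of 0.746 as made, while the keep standing at the end is 0.697, with 57.5% of the charge as crystals.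

All runs come from a simulation from invented constants, and the scatter is random.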